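The pyranone of flavone unit 1 is disconnected at O1–C8a, C4–C4a and O1–C2. Its ring A (C4a–C8a) holds O1 on C8a and the C4 carbonyl on the neighbouring C4a beside the C5 oxygen, with hydrogen on C6 and C8. This maps onto 3,5-bis(benzyloxy)benzyne when a carboxylate oxygen bonds to the aryne carbon far from the flanking ether. One operation therefore inserts the aryne into the acyl C–O bond of an arylpropiolic acid and lets the freed phenoxide close the pyranone. That acid already carries the complete benzyl-protected apigenin unit at C3′ of the 4′,5′-dimethoxyphenyl ring B and comes from a Suzuki coupling, alkyne homologation and carboxylation.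

Key step: step 9

Remark: the target SMILES defines no stereo element (the 3′–8″ biaryl axis is unspecified), so no stereocontrol is planned; apigenin, 3-bromo-4,5-dimethoxybenzaldehyde and 3,5-bis(benzyloxy)phenol are taken as purchasable.

Step 1
Reactants: 1 apigenin
Product: 2 5,7-bis(benzyloxy)-2-[4-(benzyloxy)phenyl]-4H-chromen-4-one (tri-O-benzylapigenin)
Conditions: BnBr (excess), K2CO3, DMF, 80 °C
Reagents that add atoms: benzyl bromide, BrCc1ccccc1
Why: Williamson ether synthesis; the 7- and 4′-phenoxides alkylate readily, and excess benzyl bromide with heating in DMF should also alkylate the hydrogen-bonded 5-OH, while the flavone core is stable to carbonate.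

Step 2
Reactants: 2 tri-O-benzylapigenin
Product: 3 5,7-bis(benzyloxy)-2-[4-(benzyloxy)phenyl]-8-iodo-4H-chromen-4-one
Conditions: NIS, DMF, rt→50 °C, dark
Reagents that add atoms: N-iodosuccinimide, O=C1CCC(=O)N1I
Why: Electrophilic aromatic iodination; once O5 is alkylated, 5,7-dialkoxyflavones are iodinated at C8 (ortho to O7, para to O5), which is also less shielded than C6 between two benzyloxy groups.

Step 3
Reactants: 4 3-bromo-4,5-dimethoxybenzaldehyde
Product: 5 3,4-dimethoxy-5-(4,4,5,5-tetramethyl-1,3,2-dioxaborolan-2-yl)benzaldehyde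
Conditions: B2pin2, PdCl2(dppf), KOAc, 1,4-dioxane, 90 °C
Reagents that add atoms: bis(pinacolato)diboron, CC1(C)OB(OC1(C)C)B1OC(C)(C)C(C)(C)O1
Why: Miyaura borylation; zerovalent palladium inserts into the C–Br bond and acetate mediates boryl transfer, conditions under which an aryl aldehyde and ortho-methoxy group are tolerated.

Step 4
Reactants: 3 8-iodo-tri-O-benzylapigenin; 5 3,4-dimethoxy-5-(pinacolboryl)benzaldehyde
Product: 6 3-{5,7-bis(benzyloxy)-2-[4-(benzyloxy)phenyl]-4-oxo-4H-chromen-8-yl}-4,5-dimethoxybenzaldehyde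
Conditions: Pd(OAc)2, SPhos, K3PO4, toluene/H2O, 90 °C
Reagents that add atoms: none
Why: Suzuki–Miyaura coupling; a bulky electron-rich biarylphosphine is chosen because the new C8″–C3′ bond is flanked by three ortho substituents, and aldehyde, benzyl ethers and chromone survive aqueous phosphate.

Step 5
Reactants: 6 biaryl aldehyde
Product: 7 5,7-bis(benzyloxy)-2-[4-(benzyloxy)phenyl]-8-(5-ethynyl-2,3-dimethoxyphenyl)-4H-chromen-4-one
Conditions: dimethyl (1-diazo-2-oxopropyl)phosphonate, K2CO3, MeOH/THF, 0 °C→rt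
Reagents that add atoms: dimethyl (1-diazo-2-oxopropyl)phosphonate, CC(=O)C(=[N+]=[N-])P(=O)(OC)OC
Why: Seyferth–Gilbert homologation in its Ohira–Bestmann form; methanolysis releases the diazomethylphosphonate anion, which olefinates the aldehyde, and loss of N2 with 1,2-hydrogen shift gives the terminal alkyne under carbonate conditions mild enough for the flavone.

Step 6
Reactants: 7 terminal alkyne
Product: 8 3-(3-{5,7-bis(benzyloxy)-2-[4-(benzyloxy)phenyl]-4-oxo-4H-chromen-8-yl}-4,5-dimethoxyphenyl)prop-2-ynoic acid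
Conditions: CO2 (1 atm), AgI (cat.), Cs2CO3, DMF, 50 °C; then aq. HCl, 0 °C
Reagents that add atoms: carbon dioxide, O=C=O
Why: Silver-catalysed C–H carboxylation of a terminal alkyne; the silver acetylide formed with carbonate inserts CO2, so no strong base touches the chromone, and the low temperature guards against decarboxylation.

Step 7
Reactants: 9 3,5-bis(benzyloxy)phenol
Product: 10 3,5-bis(benzyloxy)-2-bromophenol
Conditions: NBS (1.0 equiv, slow addition), CH2Cl2, −78→0 °C
Reagents that add atoms: N-bromosuccinimide, O=C1CCC(=O)N1Br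
Why: Electrophilic aromatic bromination; C2 and C6 are equivalent and ortho to the hydroxyl, whereas C4 lies between two benzyloxy groups, so one equivalent of NBS in a non-polar solvent at low temperature should give mainly the ortho monobromide.

Step 8
Reactants: 10 3,5-bis(benzyloxy)-2-bromophenol
Product: 13 3,5-bis(benzyloxy)-2-(trimethylsilyl)phenyl trifluoromethanesulfonate, via aryl trimethylsilyl ether 11 (not isolated), via lithium 2-silylphenoxide 12 (not isolated)
Conditions: HMDS, THF, 70 °C; evaporate; n-BuLi, THF, −78 °C; Tf2O, −78 °C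
Reagents that add atoms: hexamethyldisilazane, C[Si](C)(C)N[Si](C)(C)C; trifluoromethanesulfonic anhydride, O=S(=O)(OS(=O)(=O)C(F)(F)F)C(F)(F)F
Why: O-silylation, bromine–lithium exchange and retro-Brook rearrangement (anionic 1,3-silyl shift from oxygen to carbon, driven by phenoxide formation), then O-triflation; exchange at −78 °C is faster than benzylic deprotonation of the ethers.

Step 9
Reactants: 8 arylpropiolic acid; 13 silyl triflate
Product: 16 5,7-bis(benzyloxy)-2-(3-{5,7-bis(benzyloxy)-2-[4-(benzyloxy)phenyl]-4-oxo-4H-chromen-8-yl}-4,5-dimethoxyphenyl)-4H-chromen-4-one (5′-methoxybilobetin pentabenzyl ether), via 3,5-bis(benzyloxy)benzyne 14 (not isolated), via cesium ortho-acylphenoxide ynone 15 (not isolated)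
Conditions: 13 (1.5 equiv), CsF (excess), THF, 125 °C, sealed tube; then Et2NH, 60 °C
Reagents that add atoms: none
Why: Fluoride strips the silyl group of 13 and triflate departs to give aryne 14, to which the cesium carboxylate of 8 adds through oxygen at the aryne carbon remote from the neighbouring benzyloxy group, leaving the aryl anion beside that inductively withdrawing oxygen. The anion attacks the adjacent ester carbonyl through a four-membered alkoxide that opens to the ortho-acyl phenoxide 15, so O1–C8a and C4–C4a are made by formal insertion into the acyl C–O bond; this is the known aryne insertion into carboxylic acids, which continues to flavones when the acid is an arylpropiolic acid. The phenoxide then closes the pyranone by 6-endo-dig oxa-Michael addition to the ynone β-carbon (O1–C2), preferred over 5-exo-dig because only this path gives a carbonyl-stabilised allenolate, and the diethylamine finish channels any surviving ynone through a β-enaminone to the same ring. No stereocentre is formed. The step needs aryne regioselectivity, which the 3-alkoxy substituent secures, and absence of competing nucleophiles, which benzylation of all five phenols secures, while the high temperature favours acyl transfer over protonation of the aryl anion.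

Step 10
Reactants: 16 pentabenzyl ether
Product: 17 5′-methoxybilobetin
Conditions: H2 (1 atm), Pd/C (10 wt% palladium on carbon), THF/MeOH, rt
Reagents that add atoms: none
Why: Catalytic hydrogenolysis of five aryl benzyl ethers; aryl methyl ethers are inert and the vinylogous-ester C2–C3 double bonds of both chromones should not be reduced at atmospheric pressure, so the reaction is stopped once debenzylation is complete.

Compound list
1 | apigenin, 5,7-dihydroxy-2-(4-hydroxyphenyl)-4H-chromen-4-one | O=c1cc(-c2ccc(O)cc2)oc2cc(O)cc(O)c12 | starting material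
2 | 5,7-bis(benzyloxy)-2-[4-(benzyloxy)phenyl]-4H-chromen-4-one | O=c1cc(-c2ccc(OCc3ccccc3)cc2)oc2cc(OCc3ccccc3)cc(OCc3ccccc3)c12 | intermediate
3 | 5,7-bis(benzyloxy)-2-[4-(benzyloxy)phenyl]-8-iodo-4H-chromen-4-one | O=c1cc(-c2ccc(OCc3ccccc3)cc2)oc2c(I)c(OCc3ccccc3)cc(OCc3ccccc3)c12 | intermediate
4 | 3-bromo-4,5-dimethoxybenzaldehyde | O=Cc1cc(Br)c(OC)c(OC)c1 | starting material
5 | 3,4-dimethoxy-5-(4,4,5,5-tetramethyl-1,3,2-dioxaborolan-2-yl)benzaldehyde | O=Cc1cc(B2OC(C)(C)C(C)(C)O2)c(OC)c(OC)c1 | intermediate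
6 | 3-{5,7-bis(benzyloxy)-2-[4-(benzyloxy)phenyl]-4-oxo-4H-chromen-8-yl}-4,5-dimethoxybenzaldehyde | O=Cc1cc(OC)c(OC)c(-c2c(OCc3ccccc3)cc(OCc3ccccc3)c3c(=O)cc(-c4ccc(OCc5ccccc5)cc4)oc23)c1 | intermediate
7 | 5,7-bis(benzyloxy)-2-[4-(benzyloxy)phenyl]-8-(5-ethynyl-2,3-dimethoxyphenyl)-4H-chromen-4-one | C#Cc1cc(OC)c(OC)c(-c2c(OCc3ccccc3)cc(OCc3ccccc3)c3c(=O)cc(-c4ccc(OCc5ccccc5)cc4)oc23)c1 | intermediate
8 | 3-(3-{5,7-bis(benzyloxy)-2-[4-(benzyloxy)phenyl]-4-oxo-4H-chromen-8-yl}-4,5-dimethoxyphenyl)prop-2-ynoic acid | OC(=O)C#Cc1cc(OC)c(OC)c(-c2c(OCc3ccccc3)cc(OCc3ccccc3)c3c(=O)cc(-c4ccc(OCc5ccccc5)cc4)oc23)c1 | intermediate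
9 | 3,5-bis(benzyloxy)phenol | Oc1cc(OCc2ccccc2)cc(OCc2ccccc2)c1 | starting material
10 | 3,5-bis(benzyloxy)-2-bromophenol | Oc1cc(OCc2ccccc2)cc(OCc2ccccc2)c1Br | intermediate
11 | [3,5-bis(benzyloxy)-2-bromophenoxy]trimethylsilane (formed in the flask) | C[Si](C)(C)Oc1cc(OCc2ccccc2)cc(OCc2ccccc2)c1Br | intermediate
12 | lithium 3,5-bis(benzyloxy)-2-(trimethylsilyl)phenoxide (formed in the flask) | [Li+].[O-]c1cc(OCc2ccccc2)cc(OCc2ccccc2)c1[Si](C)(C)C | intermediate
13 | 3,5-bis(benzyloxy)-2-(trimethylsilyl)phenyl trifluoromethanesulfonate | C[Si](C)(C)c1c(OCc2ccccc2)cc(OCc2ccccc2)cc1OS(=O)(=O)C(F)(F)F | intermediate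
14 | 3,5-bis(benzyloxy)benzyne, 1,2-didehydro-3,5-bis(benzyloxy)benzene (formed in the flask) | C1(OCc2ccccc2)=CC(OCc2ccccc2)=CC#C1 | intermediate
15 | cesium 3,5-bis(benzyloxy)-2-[3-(3-{5,7-bis(benzyloxy)-2-[4-(benzyloxy)phenyl]-4-oxo-4H-chromen-8-yl}-4,5-dimethoxyphenyl)prop-2-ynoyl]phenoxide (formed in the flask) | [Cs+].[O-]c1cc(OCc2ccccc2)cc(OCc2ccccc2)c1C(=O)C#Cc1cc(OC)c(OC)c(-c2c(OCc3ccccc3)cc(OCc3ccccc3)c3c(=O)cc(-c4ccc(OCc5ccccc5)cc4)oc23)c1 | intermediate
16 | 5,7-bis(benzyloxy)-2-(3-{5,7-bis(benzyloxy)-2-[4-(benzyloxy)phenyl]-4-oxo-4H-chromen-8-yl}-4,5-dimethoxyphenyl)-4H-chromen-4-one | COc1cc(-c2cc(=O)c3c(OCc4ccccc4)cc(OCc4ccccc4)cc3o2)cc(-c2c(OCc3ccccc3)cc(OCc3ccccc3)c3c(=O)cc(-c4ccc(OCc5ccccc5)cc4)oc23)c1OC | intermediate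
17 | 5′-methoxybilobetin, 8-[5-(5,7-dihydroxy-4-oxo-4H-chromen-2-yl)-2,3-dimethoxyphenyl]-5,7-dihydroxy-2-(4-hydroxyphenyl)-4H-chromen-4-one | COc1cc(-c2cc(=O)c3c(O)cc(O)cc3o2)cc(-c2c(O)cc(O)c3c(=O)cc(-c4ccc(O)cc4)oc23)c1OC | target

Total step count: 10. Longest linear sequence: 7 steps (steps 1, 2, 4, 5, 6, 9, 10, from apigenin).

Steps most likely to fail

Step 9. The aryl anion may be protonated before acyl transfer, which stops the sequence at an aryl propiolate. The propiolate may also lose CO2 at 125 °C, a second aryne may arylate the intermediate phenoxide, or 5-exo closure may compete. The fallback is the classical chalcone route; it sets out from aldehyde 6 and returns at 16. Claisen–Schmidt condensation of 6 with purchased 1-[2,4-bis(benzyloxy)-6-hydroxyphenyl]ethanone (CC(=O)c1c(O)cc(OCc2ccccc2)cc1OCc1ccccc1) under KOH in EtOH/THF would give the (E)-2′-hydroxychalcone F1. Oxidative cyclisation of F1 with catalytic I2 in DMSO at 120 °C would then deliver 16. Steps 5 to 8 are not needed on this path.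

Step 4. Protodeboronation of the ortho-methoxy boronate 5 may outrun transmetalation onto the doubly ortho-substituted C8–palladium species. The fallback exchanges the roles of the partners; it sets out from iodide 3 and returns at 6. Miyaura borylation of 3 (B2pin2, PdCl2(dppf), KOAc, 1,4-dioxane, 90 °C) would give the flavone 8-boronate F2. Suzuki coupling of F2 with bromoaldehyde 4 (Pd(OAc)2, SPhos, K3PO4, toluene/H2O) would then give 6, with oxidative addition now at the unhindered, aldehyde-activated bromide.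

Step 7. Bromination at C4 or a second bromination may give mixtures that erode the supply of 10. The fallback replaces halogenation by carbamate-directed ortho-metalation; it sets out from phenol 9 and returns at 13.
- Addition of 9 to isopropyl isocyanate (Et3N cat., CH2Cl2) would give the N-isopropylcarbamate F3.
- In one flask, TBSOTf/TMEDA would silylate nitrogen to give the N-silyl carbamate F4. n-BuLi/TMEDA at −78 °C would lithiate the position between the carbamate and the C3 ether, and TMSCl would give the C-silylated N-silyl carbamate F5. Acidic work-up would remove the N-silyl group to give the 2-(trimethylsilyl)phenyl carbamate F6.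
- DBU and Et2NH in MeCN at 40 °C would cleave F6 to the amidinium phenoxide F7, which PhNTf2 would triflate in the same flask to 13.

Further compounds
F1 | step 9 | (E)-1-[2,4-bis(benzyloxy)-6-hydroxyphenyl]-3-(3-{5,7-bis(benzyloxy)-2-[4-(benzyloxy)phenyl]-4-oxo-4H-chromen-8-yl}-4,5-dimethoxyphenyl)prop-2-en-1-one | O=C(/C=C/c1cc(OC)c(OC)c(-c2c(OCc3ccccc3)cc(OCc3ccccc3)c3c(=O)cc(-c4ccc(OCc5ccccc5)cc4)oc23)c1)c1c(O)cc(OCc2ccccc2)cc1OCc1ccccc1
F2 | step 4 | 5,7-bis(benzyloxy)-2-[4-(benzyloxy)phenyl]-8-(4,4,5,5-tetramethyl-1,3,2-dioxaborolan-2-yl)-4H-chromen-4-one | O=c1cc(-c2ccc(OCc3ccccc3)cc2)oc2c(B3OC(C)(C)C(C)(C)O3)c(OCc3ccccc3)cc(OCc3ccccc3)c12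
F3 | step 7 | 3,5-bis(benzyloxy)phenyl N-(propan-2-yl)carbamate | CC(C)NC(=O)Oc1cc(OCc2ccccc2)cc(OCc2ccccc2)c1
F4 | step 7 | 3,5-bis(benzyloxy)phenyl N-(tert-butyldimethylsilyl)-N-(propan-2-yl)carbamate (in flask) | CC(C)N(C(=O)Oc1cc(OCc2ccccc2)cc(OCc2ccccc2)c1)[Si](C)(C)C(C)(C)C
F5 | step 7 | 3,5-bis(benzyloxy)-2-(trimethylsilyl)phenyl N-(tert-butyldimethylsilyl)-N-(propan-2-yl)carbamate (in flask) | CC(C)N(C(=O)Oc1cc(OCc2ccccc2)cc(OCc2ccccc2)c1[Si](C)(C)C)[Si](C)(C)C(C)(C)C
F6 | step 7 | 3,5-bis(benzyloxy)-2-(trimethylsilyl)phenyl N-(propan-2-yl)carbamate | CC(C)NC(=O)Oc1cc(OCc2ccccc2)cc(OCc2ccccc2)c1[Si](C)(C)C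
F7 | step 7 | 1,8-diazabicyclo[5.4.0]undec-7-enium 3,5-bis(benzyloxy)-2-(trimethylsilyl)phenoxide (in flask) | [O-]c1cc(OCc2ccccc2)cc(OCc2ccccc2)c1[Si](C)(C)C.C1CCC2=[NH+]CCCN2CC1
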